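**Retrosynthetic overview**

1. Polymatin A (25) ⇐ its 9-O-TBS ether 24 (desilylation).
2. 24 ⇐ acyclic iodo-aldehyde 21 by intramolecular Ni/Cr alkenylation C5→C6. The ten-membered carbocycle closes first; the C6 chromium alkoxide then closes the α-methylene-γ-lactone onto the C12 ester in the same operation (C6 set here).
3. 21 ⇐ diol 16 (9-O-silylation, 8-O-angeloylation, acetal hydrolysis). 16 ⇐ α-hydroxy aldehyde 10 + allyl bromide 14 by chelation-controlled indium Barbier reaction (C7–C8 bond; C7 and C8 set from C9).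
4. 10 ⇐ dimethyl L-malate (C9 stereocentre, C8–C10, C14) + iodo-aldehyde 4 by Stobbe-type condensation (E-C1=C10), then CO2H → CHO. 4 ⇐ pent-4-yn-1-ol; 14 ⇐ methyl acrylate + dimethoxyacetaldehyde.

Assumption: locants C1–C15 are the germacranolide locants of the target (C6 lactone carbinol, C7 ring-fusion CH, C8 angelate carbon, C9 carbinol, C10 bearing C14O2Me, C11=C13 exocyclic methylene, C12 lactone carbonyl, C15 methyl on C4); the target is 6R,7S,8S,9S as read from the SMILES; organometallic intermediates are drawn as simple monomers.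

**Route**

Step 1
Reactants: 1 pent-4-yn-1-ol
Product: 3 (E)-5-iodo-4-methylpent-4-en-1-ol, via alkenylalane 2 (not isolated)
Conditions: Me3Al (3 equiv), Cp2ZrCl2 (0.25 equiv), CH2Cl2, 0 °C → rt; then I2, THF, −30 → 0 °C
Reagents that add atoms: trimethylaluminium C[Al](C)C; iodine II
Why: Negishi Zr-catalysed syn-carboalumination of the terminal alkyne followed by iodinolysis with retention gives the (E)-trisubstituted vinyl iodide, which fixes the C4=C5 geometry.

Step 2
Reactants: 3 (E)-5-iodo-4-methylpent-4-en-1-ol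
Product: 4 (E)-5-iodo-4-methylpent-4-enal
Conditions: TEMPO (0.1 equiv), PhI(OAc)2 (1.1 equiv), CH2Cl2, rt
Reagents that add atoms: none
Why: TEMPO/PhI(OAc)2 (oxoammonium) oxidation takes the primary alcohol to the aldehyde without touching the vinyl iodide.

Step 3
Reactants: 5 dimethyl (S)-malate; 4 (E)-5-iodo-4-methylpent-4-enal
Product: 8 (2S,3E,7E)-2-hydroxy-8-iodo-3-(methoxycarbonyl)-7-methylocta-3,7-dienoic acid, via dilithio malate dianion 6 (not isolated), via paraconate-type lactone 7 (not isolated)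
Conditions: 5, LDA (2.2 equiv), THF, −78 → −20 °C; 4, −78 → 0 °C; then KOt-Bu (1.1 equiv), 0 °C → rt; aq. HCl
Reagents that add atoms: none
Why: Stobbe condensation run on the Fráter–Seebach dianion (aldol at C10, lactonisation of the aldolate onto the C8 ester, E1cB ring opening) gives the (E)-alkylidene half-ester with CO2Me trans to the chain, and the C9 stereocentre of L-malate is carried through untouched because it is an alkoxide throughout.

Step 4
Reactants: 8 (2S,3E,7E)-2-hydroxy-8-iodo-3-(methoxycarbonyl)-7-methylocta-3,7-dienoic acid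
Product: 9 methyl (2E,6E)-2-[(1S)-1,2-dihydroxyethyl]-7-iodo-6-methylhepta-2,6-dienoate
Conditions: BH3·SMe2 (2.5 equiv), THF, 0 °C → rt; MeOH then neutral aqueous work-up; used without storage
Reagents that add atoms: none
Why: Borane reduces the carboxylic acid chemoselectively (acyloxyborane pathway) and much faster than the conjugated ester or the hindered, electron-poor alkenes.

Step 5
Reactants: 9 methyl (2E,6E)-2-[(1S)-1,2-dihydroxyethyl]-7-iodo-6-methylhepta-2,6-dienoate
Product: 10 methyl (2E,6E)-2-[(1S)-1-hydroxy-2-oxoethyl]-7-iodo-6-methylhepta-2,6-dienoate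
Conditions: TEMPO (0.1 equiv), PhI(OAc)2 (1.1 equiv), CH2Cl2, 0 °C → rt; crude aldehyde used at once
Reagents that add atoms: none
Why: The oxoammonium oxidant is selective for the primary over the secondary allylic hydroxyl, giving the α-hydroxy aldehyde needed for chelation control in step 8.

Step 6
Reactants: 11 methyl acrylate; 12 2,2-dimethoxyacetaldehyde
Product: 13 methyl 3-hydroxy-4,4-dimethoxy-2-methylidenebutanoate (racemic)
Conditions: DABCO (0.5 equiv), 1,4-dioxane/H2O, rt
Reagents that add atoms: none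
Why: Morita–Baylis–Hillman reaction of an activated α-alkoxy aldehyde; the carbinol stereocentre is removed in step 7.

Step 7
Reactants: 13 methyl 3-hydroxy-4,4-dimethoxy-2-methylidenebutanoate
Product: 14 methyl (2Z)-2-(bromomethyl)-4,4-dimethoxybut-2-enoate
Conditions: NBS (1.2 equiv), Me2S (1.3 equiv), CH2Cl2, 0 °C → rt
Reagents that add atoms: N-bromosuccinimide BrN1C(=O)CCC1=O
Why: Non-acidic SN2′ bromination of the MBH alcohol through its oxysulfonium salt gives the thermodynamically preferred (Z)-2-(bromomethyl)enoate and leaves the acetal intact.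

Step 8
Reactants: 10 methyl (2E,6E)-2-[(1S)-1-hydroxy-2-oxoethyl]-7-iodo-6-methylhepta-2,6-dienoate; 14 methyl (2Z)-2-(bromomethyl)-4,4-dimethoxybut-2-enoate
Product: 16 methyl (2E,6E)-2-[(1S,2S,3R)-3-(dimethoxymethyl)-1,2-dihydroxy-4-(methoxycarbonyl)pent-4-en-1-yl]-7-iodo-6-methylhepta-2,6-dienoate, via allylindium reagent 15 (not isolated)
Conditions: In powder (1.5 equiv), THF/H2O (1:1), rt
Reagents that add atoms: none
Why: Indium Barbier 2-(alkoxycarbonyl)allylation through a chair transition state, in which the (Z)-allylindium gives the C7/C8 syn adduct and indium chelated between C8=O and the free C9–OH (Cram chelate) gives the 8,9-syn diol, so C7 and C8 are both set from the malate-derived C9 while esters, acetal and vinyl iodide are inert.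

Step 9
Reactants: 16 methyl (2E,6E)-2-[(1S,2S,3R)-3-(dimethoxymethyl)-1,2-dihydroxy-4-(methoxycarbonyl)pent-4-en-1-yl]-7-iodo-6-methylhepta-2,6-dienoate
Product: 17 methyl (2E,6E)-2-[(1S,2S,3R)-1-[tert-butyl(dimethyl)silyl]oxy-3-(dimethoxymethyl)-2-hydroxy-4-(methoxycarbonyl)pent-4-en-1-yl]-7-iodo-6-methylhepta-2,6-dienoate
Conditions: TBSCl (1.2 equiv), imidazole (2.5 equiv), DMF, 0 °C → rt
Reagents that add atoms: tert-butyldimethylsilyl chloride CC(C)(C)[Si](C)(C)Cl
Why: Sterically controlled silylation takes the allylic C9–OH, which has a planar sp2 neighbour, in preference to the C8–OH, which is flanked by the fully branched C7.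

Step 10
Reactants: 17 the 9-O-TBS alcohol from step 9; 18 angelic acid
Product: 20 methyl (2E,6E)-2-[(1S,2S,3R)-1-[tert-butyl(dimethyl)silyl]oxy-3-(dimethoxymethyl)-4-(methoxycarbonyl)-2-[(2Z)-2-methylbut-2-enoyl]oxypent-4-en-1-yl]-7-iodo-6-methylhepta-2,6-dienoate, via mixed anhydride 19 (not isolated)
Conditions: 18, 2,4,6-trichlorobenzoyl chloride, Et3N, toluene, rt; then 17, toluene, 70 °C (no DMAP)
Reagents that add atoms: none
Why: Yamaguchi esterification through the angelic/trichlorobenzoic mixed anhydride acylates the hindered C8–OH without Z→E isomerisation of the angelate and without the strong base that would trigger γ-lactonisation.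

Step 11
Reactants: 20 the 8-O-angelate dimethyl acetal from step 10
Product: 21 methyl (2E,6E)-2-[(1S,2S,3R)-1-[tert-butyl(dimethyl)silyl]oxy-3-formyl-4-(methoxycarbonyl)-2-[(2Z)-2-methylbut-2-enoyl]oxypent-4-en-1-yl]-7-iodo-6-methylhepta-2,6-dienoate
Conditions: LiBF4, MeCN/H2O (50:1), rt; crude aldehyde used at once
Reagents that add atoms: water O
Why: Mild Lewis-acid hydrolysis of the dimethyl acetal spares the TBS ether and the angelate and, being non-basic, avoids epimerisation at C7 and β-elimination of the C8 acyloxy group.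

Step 12
Reactants: 21 the iodo-aldehyde from step 11
Product: 24 9-O-(tert-butyldimethylsilyl)polymatin A (6R,7S,8S,9S), via alkenylchromium(III) species 22 (not isolated), via macrocyclic chromium alkoxide 23 (not isolated)
Conditions: CrCl2 (10 equiv), NiCl2 (0.1 equiv), DMSO/THF, 2 mM (syringe-pump addition), rt; aq. NH4Cl
Reagents that add atoms: none
Why: Intramolecular Nozaki–Hiyama–Kishi reaction in which the alkenylchromium adds to the C6 aldehyde to close the ten-membered ring and the resulting Cr(III) alkoxide acylates itself with the γ-disposed C12 methyl ester to close the α-methylene lactone in the same pot, with C6 set by Felkin–Anh attack anti to the bulky C8 branch reinforced by 1,3-anti induction from the β-acyloxy group (matched α,β-anti aldehyde), which gives the trans-fused lactone.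

Step 13
Reactants: 24 9-O-(tert-butyldimethylsilyl)polymatin A
Product: 25 Polymatin A
Conditions: HF·pyridine, THF/pyridine, 0 °C → rt
Reagents that add atoms: none
Why: Buffered fluoride desilylation frees the C9–OH without acyl migration, angelate isomerisation or Michael addition to the α-methylene lactone.

**Compound list**

1 | pent-4-yn-1-ol | C#CCCCO | starting material
2 | [(1E)-5-(dimethylalumanyloxy)-2-methylpent-1-en-1-yl]dimethylalumane | C[Al](C)/C=C(\C)CCCO[Al](C)C | intermediate
3 | (E)-5-iodo-4-methylpent-4-en-1-ol | I/C=C(\C)CCCO | intermediate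
4 | (E)-5-iodo-4-methylpent-4-enal | I/C=C(\C)CCC=O | intermediate
5 | dimethyl (S)-malate (dimethyl L-malate) | COC(=O)C[C@H](O)C(=O)OC | starting material
6 | dilithium alkoxide-enolate (dianion) of 5 | COC(=O)[C@@H]([O-])C=C([O-])OC.[Li+].[Li+] | intermediate
7 | methyl (4S)-4-hydroxy-2-[(3E)-4-iodo-3-methylbut-3-en-1-yl]-5-oxooxolane-3-carboxylate (present as lithium alkoxide; C2/C3 mixture) | O[C@H]1C(C(=O)OC)C(CC/C(C)=C/I)OC1=O | intermediate
8 | (2S,3E,7E)-2-hydroxy-8-iodo-3-(methoxycarbonyl)-7-methylocta-3,7-dienoic acid | I/C=C(\C)CC/C=C(/C(=O)OC)[C@H](O)C(=O)O | intermediate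
9 | methyl (2E,6E)-2-[(1S)-1,2-dihydroxyethyl]-7-iodo-6-methylhepta-2,6-dienoate | I/C=C(\C)CC/C=C(/C(=O)OC)[C@H](O)CO | intermediate
10 | methyl (2E,6E)-2-[(1S)-1-hydroxy-2-oxoethyl]-7-iodo-6-methylhepta-2,6-dienoate | I/C=C(\C)CC/C=C(/C(=O)OC)[C@H](O)C=O | intermediate
11 | methyl acrylate | C=CC(=O)OC | starting material
12 | 2,2-dimethoxyacetaldehyde | COC(OC)C=O | starting material
13 | methyl 3-hydroxy-4,4-dimethoxy-2-methylidenebutanoate (racemic) | C=C(C(=O)OC)C(O)C(OC)OC | intermediate
14 | methyl (2Z)-2-(bromomethyl)-4,4-dimethoxybut-2-enoate | BrC/C(C(=O)OC)=C\C(OC)OC | intermediate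
15 | [(2Z)-4,4-dimethoxy-2-(methoxycarbonyl)but-2-en-1-yl]indium dibromide (allylindium reagent, formal drawing) | Br[In](Br)C/C(C(=O)OC)=C\C(OC)OC | intermediate
16 | methyl (2E,6E)-2-[(1S,2S,3R)-3-(dimethoxymethyl)-1,2-dihydroxy-4-(methoxycarbonyl)pent-4-en-1-yl]-7-iodo-6-methylhepta-2,6-dienoate | I/C=C(\C)CC/C=C(/C(=O)OC)[C@H](O)[C@@H](O)[C@H](C(OC)OC)C(=C)C(=O)OC | intermediate
17 | methyl (2E,6E)-2-[(1S,2S,3R)-1-[tert-butyl(dimethyl)silyl]oxy-3-(dimethoxymethyl)-2-hydroxy-4-(methoxycarbonyl)pent-4-en-1-yl]-7-iodo-6-methylhepta-2,6-dienoate | I/C=C(\C)CC/C=C(/C(=O)OC)[C@H](O[Si](C)(C)C(C)(C)C)[C@@H](O)[C@H](C(OC)OC)C(=C)C(=O)OC | intermediate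
18 | angelic acid, (2Z)-2-methylbut-2-enoic acid | C/C=C(/C)C(=O)O | starting material
19 | (2Z)-2-methylbut-2-enoic 2,4,6-trichlorobenzoic anhydride | C/C=C(/C)C(=O)OC(=O)c1c(Cl)cc(Cl)cc1Cl | intermediate
20 | methyl (2E,6E)-2-[(1S,2S,3R)-1-[tert-butyl(dimethyl)silyl]oxy-3-(dimethoxymethyl)-4-(methoxycarbonyl)-2-[(2Z)-2-methylbut-2-enoyl]oxypent-4-en-1-yl]-7-iodo-6-methylhepta-2,6-dienoate | I/C=C(\C)CC/C=C(/C(=O)OC)[C@H](O[Si](C)(C)C(C)(C)C)[C@@H](OC(=O)/C(C)=C\C)[C@H](C(OC)OC)C(=C)C(=O)OC | intermediate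
21 | methyl (2E,6E)-2-[(1S,2S,3R)-1-[tert-butyl(dimethyl)silyl]oxy-3-formyl-4-(methoxycarbonyl)-2-[(2Z)-2-methylbut-2-enoyl]oxypent-4-en-1-yl]-7-iodo-6-methylhepta-2,6-dienoate | I/C=C(\C)CC/C=C(/C(=O)OC)[C@H](O[Si](C)(C)C(C)(C)C)[C@@H](OC(=O)/C(C)=C\C)[C@H](C=O)C(=C)C(=O)OC | intermediate
22 | C5-dichlorochromium(III) alkenyl species derived from 21 (iodine replaced by CrCl2) | Cl[Cr](Cl)/C=C(\C)CC/C=C(/C(=O)OC)[C@H](O[Si](C)(C)C(C)(C)C)[C@@H](OC(=O)/C(C)=C\C)[C@H](C=O)C(=C)C(=O)OC | intermediate
23 | ten-membered C6-alkoxide (drawn as the free C6 alcohol): cyclodeca-1(10),4-diene bearing 6-OH, the methyl acrylate unit on C7, 8-O-angelate, 9-OTBS and C10-CO2Me | COC(=O)C(=C)[C@H]1[C@H](O)/C=C(\C)CC/C=C(/C(=O)OC)[C@H](O[Si](C)(C)C(C)(C)C)[C@H]1OC(=O)/C(C)=C\C | intermediate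
24 | 9-O-(tert-butyldimethylsilyl)polymatin A (6R,7S,8S,9S) | C=C1C(=O)O[C@@H]2/C=C(\C)CC/C=C(/C(=O)OC)[C@H](O[Si](C)(C)C(C)(C)C)[C@@H](OC(=O)/C(C)=C\C)[C@@H]12 | intermediate
25 | Polymatin A | C=C1C(=O)O[C@@H]2/C=C(\C)CC/C=C(/C(=O)OC)[C@H](O)[C@@H](OC(=O)/C(C)=C\C)[C@@H]12 | target

**Step count**

Total: 13 steps. Longest linear sequence: 11 steps (1 → 2 → 3 → 4 → 5 → 8 → 9 → 10 → 11 → 12 → 13); steps 6–7 are the side branch to bromide 14.

**Three steps most likely to fail, with fallbacks**

Step 12 (Ni/Cr ring closure with lactonisation). The risks are oligomerisation or strain in the medium-ring closure, the wrong C6 epimer (cis-lactone), and β-elimination or C7 epimerisation of the β-acyloxy aldehyde 21. The fallback sets out from 16 and comes back at 24. It puts the ester on after the rings are made and uses a rigidifying ring during cyclisation. Acetone/2,2-dimethoxypropane with PPTS converts 16 into the 8,9-O-isopropylidene dimethyl acetal F1. Amberlyst-15 in wet acetone unmasks only the aldehyde to give the acetonide aldehyde F2, a β-alkoxy aldehyde that cannot eliminate and whose trans-dioxolane pre-folds the chain. The same Ni/Cr cyclisation–lactonisation then gives the macrocyclic acetonide lactone F3. Aqueous acetic acid frees the 8,9-diol F4, TBSCl/imidazole silylates the allylic 9-OH to give the 9-O-TBS 8-alcohol F5, and Yamaguchi acylation of F5 with 19 gives 24.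

Step 9 (regioselective silylation of O9 in diol 16). If the two secondary hydroxyls are not differentiated, the fallback sets out from 16 and comes back at 25, using the molecule's own acetal as the O9 protecting group. PPTS in CH2Cl2 with molecular sieves closes O9 onto C6 with loss of methanol to give the cyclic methyl acetal (methyl furanoside, anomeric mixture) F6; O8 cannot take part because it would give a four-membered ring. Yamaguchi acylation with 19 gives the 8-O-angelate furanoside F7, and aqueous acid (Amberlyst-15, wet acetone) gives the lactol F8. F8 is subjected directly to the Ni/Cr conditions: the open hydroxy-aldehyde tautomer cyclises and lactonises, giving 25 without a silyl group. This is one step shorter but relies on the lactol supplying enough free aldehyde.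

Step 5 (selective oxidation to the labile α-hydroxy aldehyde 10; diol 9 can also γ-lactonise onto the C14 ester). The fallback sets out from 8 and comes back at 16, avoiding both 9 and isolated 10. 2,2-Dimethoxypropane/PPTS converts the α-hydroxy acid 8 into the 2,2-dimethyl-1,3-dioxolan-4-one F9. DIBAL-H (1.05 equiv, CH2Cl2, −78 °C) reduces this activated acylal-type carbonyl in preference to the hindered conjugated methyl ester, giving the dioxolanol (masked α-hydroxy aldehyde) F10. In the mildly acidic aqueous indium medium of step 8, F10 releases the α-hydroxy aldehyde in situ and is trapped by the allylindium from 14 to give 16.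

**Further compounds**

F1 | step 12 | 8,9-O-isopropylidene derivative of 16 (dimethyl acetal retained) | I/C=C(\C)CC/C=C(/C(=O)OC)[C@@H]1OC(C)(C)O[C@H]1[C@H](C(OC)OC)C(=C)C(=O)OC
F2 | step 12 | 8,9-O-isopropylidene C6 aldehyde | I/C=C(\C)CC/C=C(/C(=O)OC)[C@@H]1OC(C)(C)O[C@H]1[C@H](C=O)C(=C)C(=O)OC
F3 | step 12 | 8,9-O-isopropylidene-8-desangeloylpolymatin A (macrocyclic acetonide lactone) | C=C1C(=O)O[C@@H]2/C=C(\C)CC/C=C(/C(=O)OC)[C@@H]3OC(C)(C)O[C@H]3[C@@H]12
F4 | step 12 | 8-desangeloylpolymatin A (8,9-diol) | C=C1C(=O)O[C@@H]2/C=C(\C)CC/C=C(/C(=O)OC)[C@H](O)[C@@H](O)[C@@H]12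
F5 | step 12 | 9-O-(tert-butyldimethylsilyl)-8-desangeloylpolymatin A | C=C1C(=O)O[C@@H]2/C=C(\C)CC/C=C(/C(=O)OC)[C@H](O[Si](C)(C)C(C)(C)C)[C@@H](O)[C@@H]12
F6 | step 9 | cyclic methyl acetal of 16 (O9–C6 tetrahydrofuran, 8-OH free, anomeric mixture) | I/C=C(\C)CC/C=C(/C(=O)OC)[C@@H]1OC(OC)[C@H](C(=C)C(=O)OC)[C@@H]1O
F7 | step 9 | 8-O-angelate of F6 | I/C=C(\C)CC/C=C(/C(=O)OC)[C@@H]1OC(OC)[C@H](C(=C)C(=O)OC)[C@@H]1OC(=O)/C(C)=C\C
F8 | step 9 | lactol from F7 (C6 hemiacetal, anomeric mixture) | I/C=C(\C)CC/C=C(/C(=O)OC)[C@@H]1OC(O)[C@H](C(=C)C(=O)OC)[C@@H]1OC(=O)/C(C)=C\C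
F9 | step 5 | methyl (2E,6E)-2-[(4S)-2,2-dimethyl-5-oxo-1,3-dioxolan-4-yl]-7-iodo-6-methylhepta-2,6-dienoate | I/C=C(\C)CC/C=C(/C(=O)OC)[C@@H]1OC(C)(C)OC1=O
F10 | step 5 | methyl (2E,6E)-2-[(4S)-5-hydroxy-2,2-dimethyl-1,3-dioxolan-4-yl]-7-iodo-6-methylhepta-2,6-dienoate (hemiacetal mixture) | I/C=C(\C)CC/C=C(/C(=O)OC)[C@@H]1OC(C)(C)OC1O
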